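The data are calculated with made-up constants; the scatter is artificial.

At 25 °C and after 6.0 min, the noon run and beta look alike: same feed, same reagent, and a charge of 0.19 M against 0.21 M. Gamma has the same reagent and temperature, but takes 0.10 M and goes in at once.

| setting | winter | noon | gamma | beta |
|---|---|---|---|---|
| substrate | 0.081 M (fed, over 80 s) | 0.19 M (fed, over 80 s) | 0.10 M | 0.21 M (fed, over 80 s) |
| reagent | 0.231 M | 0.231 M | 0.231 M | 0.231 M |
| temperature | 10 °C | 25 °C | 25 °C | 25 °C |
| remark | run made earlier | run made earlier | everything together at the start |  |
| time |  |  | 6.0 min | 6.0 min |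

| run | time / min | target / % | side product / % | substrate / % |
|---|---|---|---|---|
| winter | 0.667 | 0 | 0 | 48.8 |
| winter | 2.00 | 1.2 | 0 | 96.1 |
| winter | 3.00 | 0.6 | 0.2 | 93.3 |
| winter | 5.00 | 1.7 | 0 | 87.4 |
| winter | 8.00 | 3.3 | 0 | 81.2 |
| winter | 10.0 | 4.5 | 0.9 | 76.6 |
| winter | 12.0 | 6.6 | 1.7 | 72.9 |
| noon | 0.500 | 0.3 | 0.2 | 36.6 |
| noon | 0.667 | 0.4 | 0.6 | 49.8 |
| noon | 1.00 | 0.5 | 0.2 | 71.5 |
| noon | 1.50 | 1.4 | 0 | 92.5 |
| noon | 2.50 | 4.0 | 2.1 | 84.2 |
| noon | 4.00 | 8.2 | 6.2 | 73.1 |
| noon | 6.00 | 12.9 | 14.9 | 59.6 |

(readings scatter by 0.5 percentage points)

- percent here means substrate units held: one side product counts as two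
- the numbers in the tables scatter with a standard deviation of 0.5 percentage points
- percentages count the whole charge, also what has not yet gone in

* the flask that ends with the higher share of target in all that became target or side product, or "neither" when 2 percentage points or less lies between them (gamma / beta / neither)
* share of target in all that became target or side product, gamma
* share of target in all that became target or side product, beta

At 6.00 min, noon reads target 12.9 % and side product 14.9 %, so its share of target (the selectivity) reads 46.4 %.

One side product holds two substrate units, so I take it that two species meet to form it. In percent of the charge, its rate then rises with the charge, but the rate of target does not. Divide one rate by the other and the ratio still moves along a run: noon's side product over target reads 0.525 at 2.50 min and 1.16 at 6.00 min. So I compare flasks at the same clock time, where time cancels. At fixed reagent, temperature and clock time, side product over target should grow in proportion to the charge.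

Noon gives 6.08 L mol⁻¹, a reading with its scatter. I call this the side load, side product over target divided by the charge. I treat the feed as short, since 1.3 min is less than 6.0 min.

share = target / (target + side product) = 1 / (1 + side load × charge)

gamma: 1 / (1 + 6.08 L mol⁻¹ × 0.10 M) = 62.2 %

beta: 1 / (1 + 6.08 L mol⁻¹ × 0.21 M) = 43.9 %

So I expect beta to end lower than noon's 46.4 %, with its larger charge.

The forecast says gamma, with gamma at 63 % and beta at 44.5 %: “Gamma is clearly higher because side-product formation scales with concentration.” My two figures are a little lower than its figures , and they pick the same flask.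

The flask gives gamma: gamma ends at 61.7 % and beta at 43.4 %.

    substrate + reagent ⇌ intermediate (K = 11.0 L mol⁻¹, k = 0.00710 L mol⁻¹ s⁻¹, Ea = 55.0 kJ mol⁻¹, ΔH = −23.0 kJ mol⁻¹)
    substrate + target → side product (k = 0.0280 L mol⁻¹ s⁻¹, Ea = 70.0 kJ mol⁻¹)
    intermediate ⇌ target + released group (K = 0.430 M, k = 0.00630 s⁻¹, Ea = 86.0 kJ mol⁻¹, ΔH = 13.0 kJ mol⁻¹)
    (constants at 25 °C)

For the bench, the dilute flask gives the higher share of target. Reckoned back from these shares, the side load is 6.21 L mol⁻¹ in gamma and 6.21 L mol⁻¹ in beta, against 6.08 L mol⁻¹ at noon. At the concentration of beta, the side load gives gamma 43.9 %. Take away the difference in substrate concentration, giving gamma the charge of beta, and gamma ends at 40.7 %, which is 21 percentage points lower, so substrate concentration is a part of the gap. The side load holds at equal clock time, and the length of the run is the main reason beta stands at 43.4 %: against a run ten times as long, which ends at 12.6 %, that is 31 points higher.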